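**Plan**

- Numbering: oxane O1, C2 (aryl), C3 (arm C8H2–C9H=C10H–aryl), C4, C5, C6; carbinol carbon C7. The unit aryl–C7(O)–C5(C4)–C6–O1 is what an (E)-aryl alkene becomes when C5 gains a formaldehyde carbon and C7 an oxygen, and this is what makes a formaldehyde Prins reaction possible.
- Cuts, in retrosynthetic order: C2–aryl (oxocarbenium ion + arylzinc), C9=C10 (cross-metathesis), C3–C8 (lactone enolate allylation), O1–C2 (lactone of a diol ester), C5–C6 together with C7–O (Prins), C3–C4 (Johnson–Claisen), C5–C7 (vinyl Grignard).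
- Forward: the pentenoate chain is built (steps 1–2); a temporary 1,3-dioxane is closed on it (step 3) and exchanged for the six-membered lactone that becomes the oxane ring (step 4). C3 is allylated and corrected (6–7), C2 is arylated via lactol and sulfone (8–10), the arm is completed by metathesis (11), and the masked phenol is unveiled and the silyl groups removed (12–13).
- Stereochemistry: C5 from the chiral acid; C7 from suprafacial, trans closure on the (E)-alkene; C3 from kinetic protonation of the lactone enolate (cis to C5); C2 from axial attack on the oxocarbenium ion (cis to C3 and C5).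

Key step: step 3

Remark 1: the oxygen of the phenol ring on C7 is carried as bromine up to step 12, because a para-oxygen donor would make the alkene of step 3 and the C7–O bond in the acidic steps 3, 4 and 9 prone to ionisation.
Remark 2: the sense of induction of the chiral acid for a β-substituted aryl alkene is assumed, and the catalyst antipode that gives (4R,5R)-8 is used; paraformaldehyde serves as formaldehyde 7. TBS = tert-butyldimethylsilyl.

**Step 1**
Reactants: 1 4-bromobenzaldehyde; 2 vinylmagnesium bromide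
Product: 3 rac-1-(4-bromophenyl)prop-2-en-1-ol
Conditions: THF, −78 → 0 °C
Reagents that add atoms: none
Why: Grignard 1,2-addition of the vinyl group to the aldehyde; the carbinol centre is racemic and is erased in step 2.

**Step 2**
Reactants: 3 rac-1-(4-bromophenyl)prop-2-en-1-ol; 4 trimethyl orthoacetate
Product: 6 methyl (E)-5-(4-bromophenyl)pent-4-enoate, via ketene acetal 5 (not isolated)
Conditions: MeC(OMe)3 (excess), EtCO2H (cat.), 110 → 130 °C, MeOH distilled off
Reagents that add atoms: none
Why: Johnson–Claisen rearrangement, in which acid-catalysed exchange gives ketene acetal 5 and its chair-like [3,3] shift with the aryl group equatorial should deliver the (E)-alkene and the two-carbon ester arm.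

**Step 3**
Reactants: 6 methyl (E)-5-(4-bromophenyl)pent-4-enoate; 7 formaldehyde (two units, as paraformaldehyde)
Product: 8 methyl 3-[(4R,5R)-4-(4-bromophenyl)-1,3-dioxan-5-yl]propanoate
Conditions: (CH2O)n (4 equiv), chiral imino-imidodiphosphate acid (two 3,3′-bis(perfluoro-2-naphthyl)-BINOL units on a P(=O)–NH–P(=NSO2CF3) core, 5 mol%), cyclohexane, 30 °C
Reagents that add atoms: none
Why: The confined acid protonates a formaldehyde oligomer inside its chiral pocket, the electrophilic CH2 carbon bonds to C5 of the alkene while positive charge builds at the benzylic carbon C7, and the hydroxyl oxygen of the second formaldehyde unit takes up that charge. This is the Brønsted-acid-catalysed asymmetric intermolecular Prins reaction of aryl alkenes with paraformaldehyde to 4-aryl-1,3-dioxanes, here applied to a β-alkylated member; the acid-catalysed Prins reaction of (E)-1-arylalkenes to trans-4,5-disubstituted dioxanes is classical. The dioxane closes through a six-membered chair-like transition state in which the hemiformal oxygen adds to C7, the second bond of a formal and highly asynchronous (4+2) addition across the alkene. C5 is set by the chiral counteranion, which selects the alkene face that the formaldehyde carbon attacks; C7 follows from delivery of carbon and oxygen to the same face of the (E)-alkene, and a stepwise closure would also place aryl and chain trans-diequatorial. The step needs face selection at C5, trans closure and the regiochemistry carbon-to-C5/oxygen-to-C7; the aryl group directs charge to C7, the (E)-geometry fixes the trans relation, and the para-bromine keeps the alkene in the electronic range of ordinary styrenes so that cationic oligomerisation and capture of C7 by the ester carbonyl should not compete.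

**Step 4**
Reactants: 8 methyl 3-[(4R,5R)-4-(4-bromophenyl)-1,3-dioxan-5-yl]propanoate
Product: 10 (5R)-5-[(R)-(4-bromophenyl)(hydroxy)methyl]oxan-2-one, via diol ester 9 (not isolated)
Conditions: HCl (1.25 M in MeOH), 60 °C; evaporate; PPTS (cat.), PhMe, 50 °C
Reagents that add atoms: none
Why: Acid-catalysed transacetalisation passes the formaldehyde carbon to methanol as volatile dimethoxymethane without breaking the C7–O bond (a 4-bromophenyl carbinol does not ionise readily), and kinetic lactonisation then closes the six-membered lactone through the primary hydroxyl, which acylates faster than the hindered benzylic one; C5 and C7 are untouched.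

**Step 5**
Reactants: 10 (5R)-5-[(R)-(4-bromophenyl)(hydroxy)methyl]oxan-2-one
Product: 11 (5R)-5-[(R)-(4-bromophenyl)(tert-butyldimethylsilyloxy)methyl]oxan-2-one
Conditions: TBSOTf, 2,6-lutidine, CH2Cl2, −78 → 0 °C
Reagents that add atoms: tert-butyldimethylsilyl trifluoromethanesulfonate, CC(C)(C)[Si](C)(C)OS(=O)(=O)C(F)(F)F
Why: Silyl triflate silylation of a hindered secondary benzylic alcohol under lutidine buffering, which the lactone tolerates.

**Step 6**
Reactants: 11 (5R)-5-[(R)-(4-bromophenyl)(tert-butyldimethylsilyloxy)methyl]oxan-2-one; 12 allyl bromide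
Product: 14 (3R,5R)-5-[(R)-(4-bromophenyl)(tert-butyldimethylsilyloxy)methyl]-3-(prop-2-enyl)oxan-2-one, via lithium enolate 13 (not isolated)
Conditions: LiN(i-Pr)2 (1.1 equiv), THF, −78 °C; then allyl bromide, −78 → −40 °C
Reagents that add atoms: none
Why: Lactone enolate alkylation, in which the electrophile should enter axially on the half-chair enolate that keeps the C5 substituent pseudo-equatorial and so give mainly the 3,5-trans isomer (C3 is reset in step 7).

**Step 7**
Reactants: 14 (3R,5R)-5-[(R)-(4-bromophenyl)(tert-butyldimethylsilyloxy)methyl]-3-(prop-2-enyl)oxan-2-one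
Product: 16 (3S,5R)-5-[(R)-(4-bromophenyl)(tert-butyldimethylsilyloxy)methyl]-3-(prop-2-enyl)oxan-2-one, via lithium enolate 15 (not isolated)
Conditions: LiN(i-Pr)2 (1.3 equiv), THF, −78 °C; then 2,6-di-tert-butyl-4-methylphenol, −78 °C
Reagents that add atoms: none
Why: Enolisation and kinetic protonation, in which the proton should take the same axial path as the electrophile of step 6 and arrive trans to the C5 substituent, so that the allyl group ends equatorial and cis (3S), which is also the more stable diequatorial lactone.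

**Step 8**
Reactants: 16 (3S,5R)-5-[(R)-(4-bromophenyl)(tert-butyldimethylsilyloxy)methyl]-3-(prop-2-enyl)oxan-2-one
Product: 17 (3S,5R)-5-[(R)-(4-bromophenyl)(tert-butyldimethylsilyloxy)methyl]-3-(prop-2-enyl)oxan-2-ol (both C2 epimers)
Conditions: i-Bu2AlH (1.2 equiv), CH2Cl2, −78 °C; aq. potassium sodium tartrate
Reagents that add atoms: none
Why: Partial hydride reduction of a lactone, which at low temperature stops at the aluminium hemiacetal and gives the lactol on work-up, with aryl bromide, silyl ether and alkene inert.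

**Step 9**
Reactants: 17 (3S,5R)-5-[(R)-(4-bromophenyl)(tert-butyldimethylsilyloxy)methyl]-3-(prop-2-enyl)oxan-2-ol
Product: 18 (3S,5R)-2-(benzenesulfonyl)-5-[(R)-(4-bromophenyl)(tert-butyldimethylsilyloxy)methyl]-3-(prop-2-enyl)oxane (both C2 epimers)
Conditions: PhSO2H (3 equiv), CaCl2, CH2Cl2, rt
Reagents that add atoms: benzenesulfinic acid, O=S(O)c1ccccc1
Why: Acid-promoted exchange of the anomeric hydroxyl for sulfinate (formation of a 2-sulfonyl cyclic ether from a lactol), driven by CaCl2 as desiccant; the C2 configuration is irrelevant because C2 is ionised in step 10.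

**Step 10**
Reactants: 18 (3S,5R)-2-(benzenesulfonyl)-5-[(R)-(4-bromophenyl)(tert-butyldimethylsilyloxy)methyl]-3-(prop-2-enyl)oxane; 19 (4-bromophenoxy)(tert-butyl)dimethylsilane
Product: 22 (2R,3S,5R)-5-[(R)-(4-bromophenyl)(tert-butyldimethylsilyloxy)methyl]-2-[4-(tert-butyldimethylsilyloxy)phenyl]-3-(prop-2-enyl)oxane, via aryl Grignard reagent 20 (not isolated), via diarylzinc 21 (not isolated)
Conditions: 19, Mg, THF, 45 °C; ZnBr2 (0.5 equiv per Grignard), 0 °C → rt; then 18, THF, rt
Reagents that add atoms: none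
Why: Substitution of a 2-sulfonyl cyclic ether by an organozinc reagent, in which zinc-assisted loss of sulfinate gives the cyclic oxocarbenium ion and the aryl group should add axially to the half-chair that keeps the C3 and C5 substituents pseudo-equatorial, placing the aryl group cis to both (2R) under mild conditions that should not re-ionise the product.

**Step 11**
Reactants: 22 (2R,3S,5R)-5-[(R)-(4-bromophenyl)(tert-butyldimethylsilyloxy)methyl]-2-[4-(tert-butyldimethylsilyloxy)phenyl]-3-(prop-2-enyl)oxane; 23 tert-butyl(4-ethenylphenoxy)dimethylsilane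
Product: 24 (2R,3S,5R)-5-[(R)-(4-bromophenyl)(tert-butyldimethylsilyloxy)methyl]-2-[4-(tert-butyldimethylsilyloxy)phenyl]-3-[(E)-3-[4-(tert-butyldimethylsilyloxy)phenyl]prop-2-enyl]oxane
Conditions: 23 (3 equiv), second-generation Grubbs catalyst RuCl2(=CHPh)(PCy3)(SIMes) (5 mol%), CH2Cl2, 40 °C
Reagents that add atoms: none
Why: Olefin cross-metathesis of the terminal allyl group with the styrene, driven by loss of ethene and expected to give the aryl-conjugated (E)-alkene.

**Step 12**
Reactants: 24 (2R,3S,5R)-5-[(R)-(4-bromophenyl)(tert-butyldimethylsilyloxy)methyl]-2-[4-(tert-butyldimethylsilyloxy)phenyl]-3-[(E)-3-[4-(tert-butyldimethylsilyloxy)phenyl]prop-2-enyl]oxane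
Product: 26 4-[(R)-(tert-butyldimethylsilyloxy){(3R,5S,6R)-6-[4-(tert-butyldimethylsilyloxy)phenyl]-5-[(E)-3-[4-(tert-butyldimethylsilyloxy)phenyl]prop-2-enyl]oxan-3-yl}methyl]phenol, via pinacol boronate 25 (not isolated)
Conditions: B2pin2, PdCl2(dppf) (5 mol%), KOAc, 1,4-dioxane, 80 °C; then NaBO3·4H2O, THF/H2O, rt
Reagents that add atoms: sodium perborate, [Na+].[Na+].O[B-]1(O)OO[B-](O)(O)OO1
Why: Miyaura borylation of the only aryl bromide, followed by perborate oxidation (aryl shift from boron to oxygen), should unmask the third phenol under mildly basic conditions that leave the alkene and the benzylic centres alone; any aryl silyl ether lost here is due for removal in step 13 anyway.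

**Step 13**
Reactants: 26 the phenol of step 12
Product: 27 4-[(E)-3-[(2R,3S,5R)-5-[(R)-hydroxy(4-hydroxyphenyl)methyl]-2-(4-hydroxyphenyl)oxan-3-yl]prop-1-enyl]phenol
Conditions: Bu4NF, AcOH (1:1, excess), THF, 0 °C → rt
Reagents that add atoms: none
Why: Fluoride desilylation of the two aryl silyl ethers and the benzylic silyl ether, buffered with acetic acid so that the phenols stay protonated and neither benzylic C–O bond (C2, C7) is lost through a quinone methide.

**Compound list**

1 | 4-bromobenzaldehyde | O=Cc1ccc(Br)cc1 | starting material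
2 | vinylmagnesium bromide | C=C[Mg]Br | starting material
3 | rac-1-(4-bromophenyl)prop-2-en-1-ol | C=CC(O)c1ccc(Br)cc1 | intermediate
4 | trimethyl orthoacetate | CC(OC)(OC)OC | starting material
5 | 1-bromo-4-[1-(1-methoxyethenyloxy)prop-2-enyl]benzene (ketene acetal) | C=CC(OC(=C)OC)c1ccc(Br)cc1 | intermediate (not isolated)
6 | methyl (E)-5-(4-bromophenyl)pent-4-enoate | COC(=O)CC/C=C/c1ccc(Br)cc1 | intermediate
7 | formaldehyde (as paraformaldehyde) | C=O | starting material
8 | methyl 3-[(4R,5R)-4-(4-bromophenyl)-1,3-dioxan-5-yl]propanoate | COC(=O)CC[C@@H]1COCO[C@H]1c1ccc(Br)cc1 | intermediate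
9 | methyl (4R,5R)-5-(4-bromophenyl)-5-hydroxy-4-(hydroxymethyl)pentanoate | COC(=O)CC[C@H](CO)[C@@H](O)c1ccc(Br)cc1 | intermediate (not isolated)
10 | (5R)-5-[(R)-(4-bromophenyl)(hydroxy)methyl]oxan-2-one | O=C1CC[C@@H]([C@@H](O)c2ccc(Br)cc2)CO1 | intermediate
11 | (5R)-5-[(R)-(4-bromophenyl)(tert-butyldimethylsilyloxy)methyl]oxan-2-one | O=C1CC[C@@H]([C@@H](O[Si](C)(C)C(C)(C)C)c2ccc(Br)cc2)CO1 | intermediate
12 | allyl bromide | C=CCBr | starting material
13 | lithium enolate of 11 (lithium (3R)-3-[(R)-(4-bromophenyl)(tert-butyldimethylsilyloxy)methyl]-3,4-dihydro-2H-pyran-6-olate) | [Li]OC1=CC[C@@H]([C@@H](O[Si](C)(C)C(C)(C)C)c2ccc(Br)cc2)CO1 | intermediate (not isolated)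
14 | (3R,5R)-5-[(R)-(4-bromophenyl)(tert-butyldimethylsilyloxy)methyl]-3-(prop-2-enyl)oxan-2-one (3,5-trans) | O=C1[C@H](CC=C)C[C@@H]([C@@H](O[Si](C)(C)C(C)(C)C)c2ccc(Br)cc2)CO1 | intermediate
15 | lithium enolate of 14 (5-(prop-2-enyl) analogue of 13) | [Li]OC1=C(CC=C)C[C@@H]([C@@H](O[Si](C)(C)C(C)(C)C)c2ccc(Br)cc2)CO1 | intermediate (not isolated)
16 | (3S,5R)-5-[(R)-(4-bromophenyl)(tert-butyldimethylsilyloxy)methyl]-3-(prop-2-enyl)oxan-2-one (3,5-cis) | O=C1[C@@H](CC=C)C[C@@H]([C@@H](O[Si](C)(C)C(C)(C)C)c2ccc(Br)cc2)CO1 | intermediate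
17 | (3S,5R)-5-[(R)-(4-bromophenyl)(tert-butyldimethylsilyloxy)methyl]-3-(prop-2-enyl)oxan-2-ol (C2 epimers) | OC1[C@@H](CC=C)C[C@@H]([C@@H](O[Si](C)(C)C(C)(C)C)c2ccc(Br)cc2)CO1 | intermediate
18 | (3S,5R)-2-(benzenesulfonyl)-5-[(R)-(4-bromophenyl)(tert-butyldimethylsilyloxy)methyl]-3-(prop-2-enyl)oxane (C2 epimers) | O=S(=O)(c1ccccc1)C1[C@@H](CC=C)C[C@@H]([C@@H](O[Si](C)(C)C(C)(C)C)c2ccc(Br)cc2)CO1 | intermediate
19 | (4-bromophenoxy)(tert-butyl)dimethylsilane | CC(C)(C)[Si](C)(C)Oc1ccc(Br)cc1 | starting material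
20 | [4-(tert-butyldimethylsilyloxy)phenyl]magnesium bromide | CC(C)(C)[Si](C)(C)Oc1ccc([Mg]Br)cc1 | intermediate (not isolated)
21 | bis[4-(tert-butyldimethylsilyloxy)phenyl]zinc | CC(C)(C)[Si](C)(C)Oc1ccc([Zn]c2ccc(O[Si](C)(C)C(C)(C)C)cc2)cc1 | intermediate (not isolated)
22 | (2R,3S,5R)-5-[(R)-(4-bromophenyl)(tert-butyldimethylsilyloxy)methyl]-2-[4-(tert-butyldimethylsilyloxy)phenyl]-3-(prop-2-enyl)oxane | C=CC[C@H]1C[C@@H]([C@@H](O[Si](C)(C)C(C)(C)C)c2ccc(Br)cc2)CO[C@H]1c1ccc(O[Si](C)(C)C(C)(C)C)cc1 | intermediate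
23 | tert-butyl(4-ethenylphenoxy)dimethylsilane | C=Cc1ccc(O[Si](C)(C)C(C)(C)C)cc1 | starting material
24 | (2R,3S,5R)-5-[(R)-(4-bromophenyl)(tert-butyldimethylsilyloxy)methyl]-2-[4-(tert-butyldimethylsilyloxy)phenyl]-3-[(E)-3-[4-(tert-butyldimethylsilyloxy)phenyl]prop-2-enyl]oxane | CC(C)(C)[Si](C)(C)Oc1ccc(/C=C/C[C@H]2C[C@@H]([C@@H](O[Si](C)(C)C(C)(C)C)c3ccc(Br)cc3)CO[C@H]2c2ccc(O[Si](C)(C)C(C)(C)C)cc2)cc1 | intermediate
25 | analogue of 24 with 4-(4,4,5,5-tetramethyl-1,3,2-dioxaborolan-2-yl)phenyl in place of 4-bromophenyl | CC(C)(C)[Si](C)(C)Oc1ccc(/C=C/C[C@H]2C[C@@H]([C@@H](O[Si](C)(C)C(C)(C)C)c3ccc(B4OC(C)(C)C(C)(C)O4)cc3)CO[C@H]2c2ccc(O[Si](C)(C)C(C)(C)C)cc2)cc1 | intermediate (not isolated)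
26 | analogue of 24 with 4-hydroxyphenyl in place of 4-bromophenyl (name in step 12) | CC(C)(C)[Si](C)(C)Oc1ccc(/C=C/C[C@H]2C[C@@H]([C@@H](O[Si](C)(C)C(C)(C)C)c3ccc(O)cc3)CO[C@H]2c2ccc(O[Si](C)(C)C(C)(C)C)cc2)cc1 | intermediate
27 | 4-[(E)-3-[(2R,3S,5R)-5-[(R)-hydroxy(4-hydroxyphenyl)methyl]-2-(4-hydroxyphenyl)oxan-3-yl]prop-1-enyl]phenol | Oc1ccc(/C=C/C[C@H]2C[C@@H]([C@@H](O)c3ccc(O)cc3)CO[C@H]2c2ccc(O)cc2)cc1 | target

**Step count**

Total: 13 steps. Longest linear sequence: 13 steps (1 → 27); all other inputs (2, 4, 7, 12, 19, 23) are bought.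

**Steps most likely to fail**

Step 3. The β-substituent may hinder entry of the alkene into the confined pocket, so turnover could be slow, facial selection at C5 poor, or acid-induced oligomerisation of the alkene could take over.
- The fallback replaces catalyst control by a reduction/alkylation sequence and sets out from aldehyde 1.
- Homologation of 1 with ethyl diazoacetate and SnCl2 (Roskamp reaction) gives ethyl 3-(4-bromophenyl)-3-oxopropanoate F1.
- Noyori hydrogenation with RuCl2[(S)-BINAP] gives ethyl (3R)-3-(4-bromophenyl)-3-hydroxypropanoate F2.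
- Fráter–Seebach alkylation of its dianion (2 equiv LiN(i-Pr)2) with allyl bromide 12 gives the anti product ethyl (2S)-2-[(R)-(4-bromophenyl)(hydroxy)methyl]pent-4-enoate F3.
- LiAlH4 reduces the ester to (1R,2R)-1-(4-bromophenyl)-2-(prop-2-enyl)propane-1,3-diol F4.
- CH2(OMe)2 with TsOH closes (4R,5R)-4-(4-bromophenyl)-5-(prop-2-enyl)-1,3-dioxane F5.
- Hydroboration with 9-BBN and oxidation with H2O2/NaOH give 3-[(4R,5R)-4-(4-bromophenyl)-1,3-dioxan-5-yl]propan-1-ol F6.
- TEMPO/PhI(OAc)2 in aqueous MeCN gives 3-[(4R,5R)-4-(4-bromophenyl)-1,3-dioxan-5-yl]propanoic acid F7.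
- Methylation (MeI, K2CO3) returns to the route at 8.

Step 10. Axial selectivity may be lost (attack through a twist-boat or on the other half-chair, with a gauche interaction to the C3 group), or benzenesulfinic acid may be eliminated to the enol ether.
- The fallback sets C2 by reagent control before the ring is closed and sets out from lactone 16.
- Bromide 19 is converted with n-BuLi (THF, −78 °C) into [4-(tert-butyldimethylsilyloxy)phenyl]lithium F8.
- F8 adds once to 16 to give (2S,4R)-4-[(R)-(4-bromophenyl)(tert-butyldimethylsilyloxy)methyl]-5-hydroxy-1-[4-(tert-butyldimethylsilyloxy)phenyl]-2-(prop-2-enyl)pentan-1-one F9.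
- Corey–Bakshi–Shibata reduction (methyl oxazaborolidine, BH3·SMe2, excess), with the catalyst enantiomer chosen for the required ketone face, should give (1R,2S,4R)-4-[(R)-(4-bromophenyl)(tert-butyldimethylsilyloxy)methyl]-1-[4-(tert-butyldimethylsilyloxy)phenyl]-2-(prop-2-enyl)pentane-1,5-diol F10.
- TsCl/pyridine sulfonylates only the primary hydroxyl to give the 5-(4-methylbenzenesulfonate) of that diol F11.
- NaH in THF closes the oxane by displacement at the primary carbon; the C2–O bond is not broken, so its configuration is kept. This returns to the route at 22.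

Step 4. The benzylic hydroxyl may compete in ring closure or translactonisation, or the acetal exchange may be slow enough to need conditions under which C7–O solvolysis begins.
- The fallback differentiates the two hydroxyls by protection and sets out from 8.
- After the methanolysis the acid is neutralised before evaporation, so that diol ester 9 is isolated.
- TBSOTf/2,6-lutidine silylates both hydroxyls to give methyl (4R,5R)-5-(4-bromophenyl)-5-(tert-butyldimethylsilyloxy)-4-[(tert-butyldimethylsilyloxy)methyl]pentanoate F12.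
- CSA in MeOH at 0 °C removes only the primary silyl ether, giving methyl (4R,5R)-5-(4-bromophenyl)-5-(tert-butyldimethylsilyloxy)-4-(hydroxymethyl)pentanoate F13.
- F13 lactonises with PPTS in warm toluene and returns to the route at 11.

**Further compounds**

F1 | step 3 | ethyl 3-(4-bromophenyl)-3-oxopropanoate | CCOC(=O)CC(=O)c1ccc(Br)cc1
F2 | step 3 | ethyl (3R)-3-(4-bromophenyl)-3-hydroxypropanoate | CCOC(=O)C[C@@H](O)c1ccc(Br)cc1
F3 | step 3 | ethyl (2S)-2-[(R)-(4-bromophenyl)(hydroxy)methyl]pent-4-enoate | CCOC(=O)[C@@H](CC=C)[C@@H](O)c1ccc(Br)cc1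
F4 | step 3 | (1R,2R)-1-(4-bromophenyl)-2-(prop-2-enyl)propane-1,3-diol | C=CC[C@H](CO)[C@@H](O)c1ccc(Br)cc1
F5 | step 3 | (4R,5R)-4-(4-bromophenyl)-5-(prop-2-enyl)-1,3-dioxane | C=CC[C@@H]1COCO[C@H]1c1ccc(Br)cc1
F6 | step 3 | 3-[(4R,5R)-4-(4-bromophenyl)-1,3-dioxan-5-yl]propan-1-ol | OCCC[C@@H]1COCO[C@H]1c1ccc(Br)cc1
F7 | step 3 | 3-[(4R,5R)-4-(4-bromophenyl)-1,3-dioxan-5-yl]propanoic acid | OC(=O)CC[C@@H]1COCO[C@H]1c1ccc(Br)cc1
F8 | step 10 | [4-(tert-butyldimethylsilyloxy)phenyl]lithium | [Li]c1ccc(O[Si](C)(C)C(C)(C)C)cc1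
F9 | step 10 | (2S,4R)-4-[(R)-(4-bromophenyl)(tert-butyldimethylsilyloxy)methyl]-5-hydroxy-1-[4-(tert-butyldimethylsilyloxy)phenyl]-2-(prop-2-enyl)pentan-1-one | O=C(c1ccc(O[Si](C)(C)C(C)(C)C)cc1)[C@@H](CC=C)C[C@H](CO)[C@@H](O[Si](C)(C)C(C)(C)C)c1ccc(Br)cc1
F10 | step 10 | (1R,2S,4R)-4-[(R)-(4-bromophenyl)(tert-butyldimethylsilyloxy)methyl]-1-[4-(tert-butyldimethylsilyloxy)phenyl]-2-(prop-2-enyl)pentane-1,5-diol | O[C@@H](c1ccc(O[Si](C)(C)C(C)(C)C)cc1)[C@@H](CC=C)C[C@H](CO)[C@@H](O[Si](C)(C)C(C)(C)C)c1ccc(Br)cc1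
F11 | step 10 | 5-(4-methylbenzenesulfonate) of F10 | O[C@@H](c1ccc(O[Si](C)(C)C(C)(C)C)cc1)[C@@H](CC=C)C[C@H](COS(=O)(=O)c1ccc(C)cc1)[C@@H](O[Si](C)(C)C(C)(C)C)c1ccc(Br)cc1
F12 | step 4 | methyl (4R,5R)-5-(4-bromophenyl)-5-(tert-butyldimethylsilyloxy)-4-[(tert-butyldimethylsilyloxy)methyl]pentanoate | COC(=O)CC[C@H](CO[Si](C)(C)C(C)(C)C)[C@@H](O[Si](C)(C)C(C)(C)C)c1ccc(Br)cc1
F13 | step 4 | methyl (4R,5R)-5-(4-bromophenyl)-5-(tert-butyldimethylsilyloxy)-4-(hydroxymethyl)pentanoate | COC(=O)CC[C@H](CO)[C@@H](O[Si](C)(C)C(C)(C)C)c1ccc(Br)cc1
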